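**Plan**

- Cuts: in the dienone ring (ring B) the C(=O)–C(OMe) bond and the CH=–C(spiro) bond are cut to release one methoxyacetylene. The spiro 3-methoxycyclobutenone that remains is cut at C(spiro)–C(OMe) and C(=O)–CH into a cyclohexylketene and a second methoxyacetylene. The ketene carbon, both aryl–ring bonds and the 3-methyl are then removed back to (S)-2-ethyl-5-methylcyclohexenone.
- Enabling feature: around the spiro carbon, ring B reads C(OMe)=CH–C(=O)–C(OMe)=CH. The first three carbons are a 3-alkoxycyclobutenone closed on the spiro atom and the last two are an alkoxyalkyne, so ring B is one carboxyl carbon plus two HC≡COMe. The acyl–C(spiro) bond of the four-membered ring is absent from the target and serves as the temporary bond.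
- Forward order: ring A by organocatalytic annulation (step 1), first aryl (2), 1,3-carbonyl transposition with methyl delivery (3, 4), hydrogenation (5), second aryl (6), one-carbon homologation to the acid (7–9), ketene/ynol ether [2+2] (11), rhodium-catalysed insertion of the second ynol ether, which closes ring B last (12).
- Stereochemistry: the C–Me centre comes from the amine catalyst; the first aryl goes anti to it; ethyl and 3-methyl come from syn hydrogenation anti to that aryl; the second aryl settles equatorial. The spiro centre is set by equatorial closure of the ketene cycloaddition (away from the axial methyl) and is carried through the insertion with retention.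

Key step: step 12

Remark: tert-butyl 3-oxohexanoate is taken as a catalogue compound, and the sense of induction in step 1 follows the usual shielding model for diarylprolinol silyl ethers (nucleophile anti to the shielding group on the E-iminium), so the (R)-catalyst is taken to give (S)-5.

**Route**

Step 1
Reactants: 1 (E)-crotonaldehyde; 2 tert-butyl 3-oxohexanoate
Product: 5 (S)-2-ethyl-5-methylcyclohex-2-en-1-one, via Michael adduct 3 (not isolated), via cyclic keto ester 4 (not isolated)
Conditions: (R)-2-{bis[3,5-bis(trifluoromethyl)phenyl](trimethylsilyloxy)methyl}pyrrolidine (10 mol %), PhCO2H (10 mol %), toluene, 0 °C → rt; then p-TsOH·H2O (20 mol %), toluene, 80 °C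
Reagents that add atoms: none
Why: Organocatalytic Robinson-type annulation in which iminium-activated asymmetric Michael addition of the β-keto ester to the enal sets the methyl-bearing centre as S (the silyloxydiarylmethyl group shields one face of the E-iminium), followed by acid-promoted intramolecular aldol condensation of the ketone γ-CH2 onto the aldehyde, tert-butyl ester cleavage and decarboxylation.

Step 2
Reactants: 5 (S)-2-ethyl-5-methylcyclohex-2-en-1-one; 6 1-bromo-2,4,5-trimethoxybenzene
Product: 9 (5S,6S)-2-ethyl-5-methyl-6-(2,4,5-trimethoxyphenyl)cyclohex-2-en-1-one, via lithium enolate 7 (not isolated), via zinc enolate 8 (not isolated)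
Conditions: LiN(SiMe3)2 (1.05 equiv), THF, −78 °C; ZnCl2 (1.1 equiv), −78 → 0 °C; Pd2(dba)3 (2 mol %), P(t-Bu)3 (8 mol %), 6, THF, rt → 45 °C
Reagents that add atoms: none
Why: Kinetic deprotonation at the only α′-methylene gives the cross-conjugated enolate, whose zinc enolate undergoes palladium-catalysed α-arylation (Negishi-type enolate arylation) with the arylpalladium unit approaching anti to the neighbouring methyl, so the new benzylic centre is set trans to it (also the more stable epimer), and the weakly basic zinc enolate does not re-enolise the product.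

Step 3
Reactants: 9 (5S,6S)-2-ethyl-5-methyl-6-(2,4,5-trimethoxyphenyl)cyclohex-2-en-1-one
Product: 10 (5S,6S)-2-ethyl-1,5-dimethyl-6-(2,4,5-trimethoxyphenyl)cyclohex-2-en-1-ol (either configuration at C1)
Conditions: MeLi, CeCl3, THF, −78 °C
Reagents that add atoms: methyllithium, [Li]C
Why: 1,2-Addition of the weakly basic organocerium reagent to the enone carbonyl outruns enolisation of the acidic benzylic α-hydrogen, and the new carbinol centre is removed in step 4, so its configuration is immaterial.

Step 4
Reactants: 10 (5S,6S)-2-ethyl-1,5-dimethyl-6-(2,4,5-trimethoxyphenyl)cyclohex-2-en-1-ol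
Product: 11 (4R,5S)-2-ethyl-3,5-dimethyl-4-(2,4,5-trimethoxyphenyl)cyclohex-2-en-1-one
Conditions: pyridinium chlorochromate [C5H5NH][CrO3Cl] (2.5 equiv), 4 Å molecular sieves, CH2Cl2, rt
Reagents that add atoms: pyridinium chlorochromate, [O-][Cr](=O)(=O)Cl.c1cc[nH+]cc1
Why: Oxidative 1,3-transposition of a tertiary allylic alcohol (Dauben–Michno/Babler oxidation), in which the chromate ester undergoes a [3,3] shift and the secondary allylic chromate is oxidised to the tetrasubstituted enone, moves the carbonyl so that the aryl-bearing carbon becomes γ and a free α′-CH2 appears, without touching the two stereocentres.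

Step 5
Reactants: 11 (4R,5S)-2-ethyl-3,5-dimethyl-4-(2,4,5-trimethoxyphenyl)cyclohex-2-en-1-one
Product: 12 (2R,3R,4R,5S)-2-ethyl-3,5-dimethyl-4-(2,4,5-trimethoxyphenyl)cyclohexan-1-one
Conditions: H2 (4 atm), 10% Pd/C, EtOAc, rt
Reagents that add atoms: none
Why: Heterogeneous catalytic hydrogenation adds both hydrogens syn to the tetrasubstituted enone from the face anti to the adjacent C4 aryl group (which A(1,2) strain with the vinylic methyl pushes pseudo-axial), so ethyl and 3-methyl end cis to each other and cis to the aryl group, the ethyl in the more stable equatorial α-position.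

Step 6
Reactants: 12 (2R,3R,4R,5S)-2-ethyl-3,5-dimethyl-4-(2,4,5-trimethoxyphenyl)cyclohexan-1-one; 6 1-bromo-2,4,5-trimethoxybenzene
Product: 15 (2R,3R,4S,5R,6R)-2-ethyl-3,5-dimethyl-4,6-bis(2,4,5-trimethoxyphenyl)cyclohexan-1-one, via lithium enolate 13 (not isolated), via zinc enolate 14 (not isolated)
Conditions: LiN(SiMe3)2 (1.05 equiv), THF, −78 °C; ZnCl2 (1.1 equiv), −78 → 0 °C; Pd2(dba)3 (2 mol %), P(t-Bu)3 (8 mol %), 6, THF, rt → 45 °C; work-up, then DBU (10 mol %), CH2Cl2, rt
Reagents that add atoms: none
Why: Kinetic deprotonation takes the unhindered α-CH2 rather than the α-CH(Et), and palladium-catalysed arylation of the zinc enolate (as in step 2) gives the α-aryl ketone whose new benzylic centre settles equatorial and trans to the 5-methyl (the thermodynamic epimer, and the only α-centre acidic enough to equilibrate under amine base), leaving C2 untouched.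

Step 7
Reactants: 15 (2R,3R,4S,5R,6R)-2-ethyl-3,5-dimethyl-4,6-bis(2,4,5-trimethoxyphenyl)cyclohexan-1-one
Product: 16 methylidene compound (15 with C1=O replaced by C1=CH2, ring stereocentres unchanged)
Conditions: Cp2TiMe2 (3 equiv), toluene, 70 °C, dark
Reagents that add atoms: dimethyltitanocene Cp2TiMe2, [CH3-].[CH3-].[Ti+4].c1cc[cH-]c1.c1cc[cH-]c1
Why: Petasis methylenation with the non-basic titanium methylidene converts the hindered, enolisable ketone to the exocyclic alkene without epimerising either α-centre.

Step 8
Reactants: 16 methylidene compound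
Product: 18 [2-ethyl-3,5-dimethyl-4,6-bis(2,4,5-trimethoxyphenyl)cyclohexyl]methanol (C2–C6 as in 15, either configuration at C1), via alkylborane 17 (not isolated)
Conditions: BH3·THF (3 equiv), THF, 0 °C → rt; then NaOH, H2O2, H2O, 0 °C → rt
Reagents that add atoms: hydrogen peroxide, OO
Why: Anti-Markovnikov hydroboration–oxidation of the 1,1-disubstituted alkene gives the primary alcohol, and the new ring CH centre becomes sp2 again in step 11, so its configuration does not matter.

Step 9
Reactants: 18 [2-ethyl-3,5-dimethyl-4,6-bis(2,4,5-trimethoxyphenyl)cyclohexyl]methanol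
Product: 20 2-ethyl-3,5-dimethyl-4,6-bis(2,4,5-trimethoxyphenyl)cyclohexane-1-carboxylic acid (C2–C6 as in 15, either configuration at C1), via aldehyde 19 (not isolated)
Conditions: TEMPO (20 mol %), PhI(OAc)2 (2.5 equiv), MeCN/H2O (1:1), rt
Reagents that add atoms: water, O
Why: Nitroxyl-catalysed oxidation takes the primary alcohol through the aldehyde hydrate to the carboxylic acid under conditions that spare the electron-rich arenes.

Step 10
Reactants: 21 chloroacetaldehyde dimethyl acetal
Product: 23 methoxyacetylene, via sodium methoxyacetylide 22 (not isolated)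
Conditions: NaNH2 (3.1 equiv), liquid NH3, −33 °C; then cold saturated aqueous NaCl; distilled into toluene
Reagents that add atoms: none
Why: Amide-induced double elimination (loss of methanol, then of HCl) from the chloroacetal gives the sodium alkoxyacetylide, which is hydrolysed and distilled as the volatile ynol ether (the classical alkoxyacetylene preparation).

Step 11
Reactants: 20 2-ethyl-3,5-dimethyl-4,6-bis(2,4,5-trimethoxyphenyl)cyclohexane-1-carboxylic acid; 23 methoxyacetylene
Product: 26 5-ethyl-3-methoxy-6,8-dimethyl-7,9-bis(2,4,5-trimethoxyphenyl)spiro[3.5]non-2-en-1-one (C1 carbonyl axial on ring A, C3–OMe carbon equatorial), via acid chloride 24 (not isolated), via ketene 25 (not isolated)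
Conditions: 1-chloro-N,N,2-trimethylprop-1-en-1-amine (1.2 equiv), CH2Cl2, 0 °C → rt; then Et3N (3 equiv), 23 (5 equiv), toluene, sealed tube, 60 °C
Reagents that add atoms: none
Why: Neutral acid chloride formation, dehydrochlorination to the dialkylketene and thermal ketene–alkyne [2+2] cycloaddition (the standard route to 3-alkoxycyclobutenones) join the nucleophilic CH terminus of the ynol ether to the ketene carbonyl carbon, after which the oxygen-bearing carbon closes onto the ring carbon from the equatorial face, away from the axial 3-methyl, which sets the spiro centre with C–OMe equatorial and C=O axial.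

Step 12
Reactants: 26 spirocyclobutenone; 23 methoxyacetylene
Product: 27 tatanan B, 11-ethyl-2,5-dimethoxy-8,10-dimethyl-7,9-bis(2,4,5-trimethoxyphenyl)spiro[5.5]undeca-1,4-dien-3-one (C1H= axial on ring A, C5(OMe)= equatorial)
Conditions: [Rh(cod)Cl]2 (5 mol %), P(C6F5)3 (20 mol %), 23 (3 equiv, slow addition), toluene, 40 °C, sealed vessel
Reagents that add atoms: none
Why: Proposed new method: monovalent rhodium adds oxidatively into the strained acyl–C(sp3) bond between C1 and the spiro carbon C4 of 26 to give a rhodacyclopentenone (a metal-bound vinylketene) with the metal on the axial face of ring A; methoxyacetylene then inserts 1,2 into the Rh–C(sp3) bond, the tertiary carbon going to the unsubstituted alkyne terminus and rhodium to the oxygen-bearing carbon, and acyl–vinyl reductive elimination from the seven-membered rhodacycle forms the C(=O)–C(OMe) bond and closes the six-membered ring B (formal [4+2], both alkyne carbons inside the new ring). The closest known reaction type is the insertion of alkynes into this same bond of cyclobutenones under zerovalent nickel or monovalent rhodium catalysis (which normally ends in a phenol), together with rhodium "cut-and-sew" couplings of cyclobutanones with π-partners; not yet shown are a fully substituted C4, which blocks aromatisation and leaves the cross-conjugated dienone, and an alkoxyacetylene as partner. No stereocentre is created: the spiro centre from step 11 is carried over because oxidative addition and migratory insertion both proceed with retention at the migrating carbon, so the new CH= carbon takes the axial site vacated by the acyl carbon and the C(OMe)= carbon stays equatorial. The step needs one orientation of the alkyne, secured by the preference of the hindered tertiary Rh–C carbon for the CH terminus and by α-oxygen stabilisation of the resulting vinyl–rhodium (as in carbometalation of alkoxyacetylenes), and it needs insertion to outrun thermal 4π ring opening of 26 and alkyne oligomerisation, secured by 40 °C, a π-acidic phosphine that speeds reductive elimination and slow addition of 23.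

**Compound list**

1 | (E)-crotonaldehyde | C/C=C/C=O | starting material
2 | tert-butyl 3-oxohexanoate | CCCC(=O)CC(=O)OC(C)(C)C | starting material
3 | Michael adduct, tert-butyl 3-oxo-2-[(2S)-4-oxobutan-2-yl]hexanoate (not isolated) | CCCC(=O)C(C(=O)OC(C)(C)C)[C@@H](C)CC=O | intermediate
4 | cyclic keto ester, tert-butyl (6S)-3-ethyl-6-methyl-2-oxocyclohex-3-ene-1-carboxylate (not isolated) | C1=C(CC)C(=O)C(C(=O)OC(C)(C)C)[C@@H](C)C1 | intermediate
5 | (S)-2-ethyl-5-methylcyclohex-2-en-1-one | C1=C(CC)C(=O)C[C@@H](C)C1 | intermediate
6 | 1-bromo-2,4,5-trimethoxybenzene | COc1cc(OC)c(OC)cc1Br | starting material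
7 | lithium enolate of 5, cross-conjugated (not isolated) | C1=C(CC)C([O-])=C[C@@H](C)C1.[Li+] | intermediate
8 | zinc enolate of 5 (not isolated) | C1=C(CC)C(O[Zn]Cl)=C[C@@H](C)C1 | intermediate
9 | (5S,6S)-2-ethyl-5-methyl-6-(2,4,5-trimethoxyphenyl)cyclohex-2-en-1-one | C1=C(CC)C(=O)[C@H](c2cc(OC)c(OC)cc2OC)[C@@H](C)C1 | intermediate
10 | (5S,6S)-2-ethyl-1,5-dimethyl-6-(2,4,5-trimethoxyphenyl)cyclohex-2-en-1-ol, C1 epimers | C1=C(CC)C(C)(O)[C@H](c2cc(OC)c(OC)cc2OC)[C@@H](C)C1 | intermediate
11 | (4R,5S)-2-ethyl-3,5-dimethyl-4-(2,4,5-trimethoxyphenyl)cyclohex-2-en-1-one | CCC1=C(C)[C@H](c2cc(OC)c(OC)cc2OC)[C@@H](C)CC1=O | intermediate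
12 | (2R,3R,4R,5S)-2-ethyl-3,5-dimethyl-4-(2,4,5-trimethoxyphenyl)cyclohexan-1-one | CC[C@@H]1[C@H](C)[C@H](c2cc(OC)c(OC)cc2OC)[C@@H](C)CC1=O | intermediate
13 | lithium enolate of 12 toward C6 (not isolated) | CC[C@@H]1[C@H](C)[C@H](c2cc(OC)c(OC)cc2OC)[C@@H](C)C=C1[O-].[Li+] | intermediate
14 | zinc enolate of 12 (not isolated) | CC[C@@H]1[C@H](C)[C@H](c2cc(OC)c(OC)cc2OC)[C@@H](C)C=C1O[Zn]Cl | intermediate
15 | (2R,3R,4S,5R,6R)-2-ethyl-3,5-dimethyl-4,6-bis(2,4,5-trimethoxyphenyl)cyclohexan-1-one (ethyl, 3-methyl and both aryl groups on one face, 5-methyl on the other) | CC[C@@H]1[C@H](C)[C@H](c2cc(OC)c(OC)cc2OC)[C@@H](C)[C@H](c2cc(OC)c(OC)cc2OC)C1=O | intermediate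
16 | methylidene compound, 15 with C=O replaced by C=CH2 | CC[C@@H]1[C@H](C)[C@H](c2cc(OC)c(OC)cc2OC)[C@@H](C)[C@H](c2cc(OC)c(OC)cc2OC)C1=C | intermediate
17 | primary alkylborane from 16, C1 epimers (not isolated) | CC[C@@H]1[C@H](C)[C@H](c2cc(OC)c(OC)cc2OC)[C@@H](C)[C@H](c2cc(OC)c(OC)cc2OC)C1CB | intermediate
18 | [2-ethyl-3,5-dimethyl-4,6-bis(2,4,5-trimethoxyphenyl)cyclohexyl]methanol, C1 epimers | CC[C@@H]1[C@H](C)[C@H](c2cc(OC)c(OC)cc2OC)[C@@H](C)[C@H](c2cc(OC)c(OC)cc2OC)C1CO | intermediate
19 | 2-ethyl-3,5-dimethyl-4,6-bis(2,4,5-trimethoxyphenyl)cyclohexane-1-carbaldehyde, C1 epimers (not isolated in step 9) | CC[C@@H]1[C@H](C)[C@H](c2cc(OC)c(OC)cc2OC)[C@@H](C)[C@H](c2cc(OC)c(OC)cc2OC)C1C=O | intermediate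
20 | 2-ethyl-3,5-dimethyl-4,6-bis(2,4,5-trimethoxyphenyl)cyclohexane-1-carboxylic acid, C1 epimers | CC[C@@H]1[C@H](C)[C@H](c2cc(OC)c(OC)cc2OC)[C@@H](C)[C@H](c2cc(OC)c(OC)cc2OC)C1C(=O)O | intermediate
21 | chloroacetaldehyde dimethyl acetal | COC(CCl)OC | starting material
22 | sodium methoxyacetylide (not isolated) | COC#[C-].[Na+] | intermediate
23 | methoxyacetylene | COC#C | intermediate
24 | acid chloride of 20 (not isolated) | CC[C@@H]1[C@H](C)[C@H](c2cc(OC)c(OC)cc2OC)[C@@H](C)[C@H](c2cc(OC)c(OC)cc2OC)C1C(=O)Cl | intermediate
25 | ketene, [2-ethyl-3,5-dimethyl-4,6-bis(2,4,5-trimethoxyphenyl)cyclohexylidene]methanone (not isolated) | CC[C@@H]1[C@H](C)[C@H](c2cc(OC)c(OC)cc2OC)[C@@H](C)[C@H](c2cc(OC)c(OC)cc2OC)C1=C=O | intermediate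
26 | 5-ethyl-3-methoxy-6,8-dimethyl-7,9-bis(2,4,5-trimethoxyphenyl)spiro[3.5]non-2-en-1-one (C=O axial, C–OMe equatorial on ring A) | CC[C@@H]1[C@H](C)[C@H](c2cc(OC)c(OC)cc2OC)[C@@H](C)[C@H](c2cc(OC)c(OC)cc2OC)[C@]12C(=O)C=C2OC | intermediate
27 | tatanan B | CC[C@@H]1[C@H](C)[C@H](c2cc(OC)c(OC)cc2OC)[C@@H](C)[C@H](c2cc(OC)c(OC)cc2OC)[C@]12C=C(OC)C(=O)C=C2OC | target

**Step count and risks**

Total: 12 steps. Longest linear sequence: 11 steps (steps 1–9, 11 and 12; step 10 makes the reagent 23).

Steps most likely to fail:

1. Step 12 (Proposed new method). The alkyne may insert in the opposite orientation (which would give the symmetrical 3,5-dimethoxy dienone). The spiro configuration may be lost if the metal-bound vinylketene exchanges faces, the more so because the metal must sit on the face of the axial methyl. Thermal ring opening of the cyclobutenone or oligomerisation of the ynol ether may outrun insertion. The fallback uses known chemistry without C–C activation; it sets out from alcohol 18 and comes back at 27. Dess–Martin periodinane gives aldehyde 19, isolated this time. Its potassium enolate (KN(SiMe3)2, THF, −78 °C) is ethynylated on the equatorial face with 1-[(trimethylsilyl)ethynyl]-1,2-benziodoxol-3(1H)-one and Bu4NF (electrophilic α-alkynylation of an enolate with a hypervalent-iodine alkyne, same facial logic as step 11) to give the α-ethynyl aldehyde F1, with formyl axial and ethynyl equatorial. Acyl Sonogashira coupling with methoxyacetyl chloride (PdCl2(PPh3)2, CuI, Et3N) gives the ynone F2. NaOMe in MeOH adds methoxide to the ynone β-carbon to give the β-methoxy enone F3 (not isolated), whose CH2OMe carbon condenses with the axial formyl group (intramolecular aldol condensation) to close ring B at the CH=C(OMe) bond and give 27.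

2. Step 11. Cycloaddition of the hindered, doubly α-branched ketene may be slow, so that ketene dimerisation or capture by chloride or amine competes, and closure on the axial face would give the wrong spiro epimer. The fallback sets out from acid 20 and comes back at 26. It passes through the same acid chloride 24 and ketene 25, but the ketene is trapped with the far more nucleophilic 1,1-dimethoxyethene (ketene–ketene acetal [2+2]) to give the 3,3-dimethoxy spirocyclobutanone F4. p-TsOH (cat.) in toluene at 40 °C then eliminates methanol to give 26.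

3. Step 5. Hydrogen may be delivered to the wrong face of the tetrasubstituted enone, because the 5-methyl favours the face that the aryl group blocks, and double-bond migration may precede reduction. The fallback sets out from enone 11 and comes back at ketone 15. The second aryl group is introduced first, under the conditions of step 6, to give the diaryl enone F5, whose ring is locked with all three substituents equatorial. NaBH4/CeCl3 (MeOH, −78 °C, Luche reduction by axial hydride) gives the allylic alcohol F6 with the hydroxyl on the face opposite both aryl groups. Hydroxyl-directed hydrogenation with [Ir(cod)(PCy3)(py)]PF6 (H2, CH2Cl2) delivers both hydrogens from the hydroxyl face to give the saturated alcohol F7. Dess–Martin oxidation, followed by DBU equilibration of the benzylic α-centre, gives 15.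

**Further compounds**

F1 | step 12 | 1-ethynyl-2-ethyl-3,5-dimethyl-4,6-bis(2,4,5-trimethoxyphenyl)cyclohexane-1-carbaldehyde (formyl axial, ethynyl equatorial) | CC[C@@H]1[C@H](C)[C@H](c2cc(OC)c(OC)cc2OC)[C@@H](C)[C@H](c2cc(OC)c(OC)cc2OC)[C@]1(C#C)C=O
F2 | step 12 | ynone, 2-ethyl-1-(4-methoxy-3-oxobut-1-yn-1-yl)-3,5-dimethyl-4,6-bis(2,4,5-trimethoxyphenyl)cyclohexane-1-carbaldehyde | CC[C@@H]1[C@H](C)[C@H](c2cc(OC)c(OC)cc2OC)[C@@H](C)[C@H](c2cc(OC)c(OC)cc2OC)[C@]1(C#CC(=O)COC)C=O
F3 | step 12 | β-methoxy enone, 1-(1,4-dimethoxy-3-oxobut-1-en-1-yl) analogue of F2 with ring carbon and acyl group cis (not isolated) | CC[C@@H]1[C@H](C)[C@H](c2cc(OC)c(OC)cc2OC)[C@@H](C)[C@H](c2cc(OC)c(OC)cc2OC)[C@]1(/C(OC)=C\C(=O)COC)C=O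
F4 | step 11 | 5-ethyl-3,3-dimethoxy-6,8-dimethyl-7,9-bis(2,4,5-trimethoxyphenyl)spiro[3.5]nonan-1-one | CC[C@@H]1[C@H](C)[C@H](c2cc(OC)c(OC)cc2OC)[C@@H](C)[C@H](c2cc(OC)c(OC)cc2OC)[C@]12C(=O)CC2(OC)OC
F5 | step 5 | (4R,5R,6R)-2-ethyl-3,5-dimethyl-4,6-bis(2,4,5-trimethoxyphenyl)cyclohex-2-en-1-one | CCC1=C(C)[C@H](c2cc(OC)c(OC)cc2OC)[C@@H](C)[C@H](c2cc(OC)c(OC)cc2OC)C1=O
F6 | step 5 | allylic alcohol from F5, hydroxyl trans to the 6-aryl group | CCC1=C(C)[C@H](c2cc(OC)c(OC)cc2OC)[C@@H](C)[C@H](c2cc(OC)c(OC)cc2OC)[C@H]1O
F7 | step 5 | saturated alcohol, the secondary alcohol corresponding to ketone 15 | CC[C@@H]1[C@H](C)[C@H](c2cc(OC)c(OC)cc2OC)[C@@H](C)[C@H](c2cc(OC)c(OC)cc2OC)[C@H]1O
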